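Ring B is disconnected at C5–C6 and C9–C10. An endo Diels–Alder reaction between the methyl-bearing double bond of 2-methoxy-5-methyl-1,4-benzoquinone and a (Z)-2-silyloxy diene closes ring B in one operation and sets three stereocentres: the cis ring fusion (H-5 syn to the C10 methyl) and C9, whose CH2O arm (C11) lies anti to that methyl. This cis-C5/C10, anti-C9 triad of ring B is the feature exploited. A chelating chiral titanium Lewis acid secures regiochemistry and absolute configuration. The precursor diene carries a TIPS enol ether (masked C8 ketone) and a TBS-protected C11 oxygen; the quinone's methoxy-enedione becomes ring A.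

Key step: step 6

Convention: labdane-type locants (ring A = C1–C5, C10; ring B = C5–C10; C11 = CH2 on C9); α is the face carrying H-5 and the C10 methyl, β the opposite face; all decalins below are cis-fused with H-5α, 10α-CH3 and the C9 arm β.
Assumption: the sense of induction of the BINOL–titanium catalyst on the chelated quinone is assigned by analogy; (R)-BINOL is written, and the (S)-ligand would be used if the adduct proved to belong to the mirror-image series.
Assumption: mono-silylated diol 4 is taken as a catalogue chemical (otherwise one silylation step from propane-1,3-diol).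

Step 1
Reactants: 1 2-methyl-1,4-benzoquinone (toluquinone)
Product: 3 2-methoxy-5-methyl-1,4-benzoquinone, via 2-methoxy-5-methylhydroquinone 2 (not isolated)
Conditions: MeOH, ZnCl2, rt → 50 °C (2 equiv of 1, the second as oxidant)
Reagents that add atoms: methanol, CO
Why: ZnCl2-promoted conjugate (Michael) addition of methanol at C5, the β-carbon of the more electron-poor enone of 1, gives hydroquinone 2, which a second equivalent of 1 re-oxidises by quinone–hydroquinone redox exchange (oxidative methoxylation).

Step 2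
Reactants: 4 3-[(tert-butyldimethylsilyl)oxy]propan-1-ol
Product: 5 3-[(tert-butyldimethylsilyl)oxy]propanal
Conditions: TEMPO (2,2,6,6-tetramethylpiperidin-1-oxyl, cat.), PhI(OAc)2, CH2Cl2, rt
Reagents that add atoms: none
Why: Oxoammonium-mediated alcohol oxidation stops at the aldehyde and leaves the TBS ether untouched.

Step 3
Reactants: 5 3-[(tert-butyldimethylsilyl)oxy]propanal; 6 vinylmagnesium bromide
Product: 7 racemic 5-[(tert-butyldimethylsilyl)oxy]pent-1-en-3-ol
Conditions: THF, −78 → 0 °C
Reagents that add atoms: none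
Why: Grignard 1,2-addition to the aldehyde; the new carbinol centre is racemic and is removed in step 4.

Step 4
Reactants: 7 racemic 5-[(tert-butyldimethylsilyl)oxy]pent-1-en-3-ol
Product: 8 5-[(tert-butyldimethylsilyl)oxy]pent-1-en-3-one
Conditions: Dess–Martin periodinane, pyridine, CH2Cl2, 0 °C
Reagents that add atoms: none
Why: Dess–Martin oxidation of the allylic alcohol under buffered, non-basic conditions should give the vinyl ketone without β-elimination of the silyloxy group.

Step 5
Reactants: 8 5-[(tert-butyldimethylsilyl)oxy]pent-1-en-3-one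
Product: 9 (3Z)-5-[(tert-butyldimethylsilyl)oxy]-3-[(triisopropylsilyl)oxy]penta-1,3-diene
Conditions: TIPSOTf, Et3N, CH2Cl2, −78 → 0 °C
Reagents that add atoms: triisopropylsilyl trifluoromethanesulfonate, CC(C)[Si](OS(=O)(=O)C(F)(F)F)(C(C)C)C(C)C
Why: Soft enolisation (O-silylation by the silyl triflate, then deprotonation by Et3N at the only α-CH2) gives the 2-silyloxy diene as the (Z)-enol ether, the geometry that keeps the CH2OTBS arm away from the vinyl group.

Step 6
Reactants: 3 2-methoxy-5-methyl-1,4-benzoquinone; 9 (3Z)-5-[(tert-butyldimethylsilyl)oxy]-3-[(triisopropylsilyl)oxy]penta-1,3-diene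
Product: 10 cis-fused endo adduct (H-5α; 10α-CH3; 9β-CH2OTBS; ring A 3-methoxy-2-ene-1,4-dione; ring B 8-OTIPS-7-ene)
Conditions: TiCl2(OiPr)2/(R)-1,1′-bi-2-naphthol (BINOL) (10–20 mol%), 4 Å MS, CH2Cl2, −40 → 0 °C
Reagents that add atoms: none
Why: Concerted, asynchronous [4+2] cycloaddition, suprafacial on both partners, of the class of Lewis-acid-promoted endo Diels–Alder reactions of 2-methoxy-5-methylbenzoquinone at its methyl-bearing double bond and of BINOL–titanium-catalysed enantioselective quinone Diels–Alder reactions. Ring B closes by cycloaddition, C9–C10 forming ahead of C5–C6. Tetravalent titanium chelated between the C4 carbonyl oxygen and the methoxy oxygen makes C10 the electrophilic terminus, which pairs with C9, the nucleophilic terminus of the silyl enol ether, while the methoxy-bearing double bond, a vinylogous ester, stays out. C5 and C10 are set by the cis geometry of the quinone double bond (H-5 syn to the C10 methyl), and C9 by the endo transition state, in which the CH2OTBS group, held outside on the s-cis diene by the (Z)-enol ether geometry, ends up anti to the C10 methyl. The absolute configuration of all three centres is set by the BINOLate ligand, which shields one face of the chelated quinone. The step needs regio-, endo- and enantioface selectivity, secured in turn by the chelate/silyloxy pairing, by secondary overlap of the diene with the enedione, and by the chiral ligand.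

Step 7
Reactants: 11 4-bromo-2-methylbutan-2-ol
Product: 12 [(4-bromo-2-methylbutan-2-yl)oxy]triethylsilane
Conditions: TESOTf, 2,6-lutidine, CH2Cl2, 0 °C
Reagents that add atoms: triethylsilyl trifluoromethanesulfonate, CC[Si](CC)(CC)OS(=O)(=O)C(F)(F)F
Why: Silylation of the tertiary alcohol with a silyl triflate and a hindered pyridine base masks the hydroxyl for Grignard formation.

Step 8
Reactants: 10 cis-fused endo adduct; 12 [(4-bromo-2-methylbutan-2-yl)oxy]triethylsilane
Product: 14 C4 carbinol (4β-OH; 4α-CH2CH2C(CH3)2OTES; ring A 3-methoxy-2-en-1-one), via Grignard reagent 13 (not isolated)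
Conditions: 12, Mg, THF, rt; CeCl3, THF, −78 °C; then 10, −78 °C
Reagents that add atoms: none
Why: Magnesium insertion followed by CeCl3-assisted Grignard 1,2-addition to the C4 ketone, the only carbonyl that is neither a vinylogous ester nor neopentylic, from the convex α face; the low basicity of the reagent protects H-5 from epimerisation, and the C4 carbinol centre is erased in step 10.

Step 9
Reactants: 14 C4 carbinol
Product: 16 4β-hydroxy-1-en-3-one (ring A C1=C2–C3=O; C4 carbinol retained), via allylic alcohol 15 (not isolated)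
Conditions: i-Bu2AlH (DIBAL-H), CH2Cl2, −78 °C; then 5% aq. oxalic acid, THF, 0 °C
Reagents that add atoms: water, O
Why: 1,2-Reduction of the vinylogous ester carbonyl at C1 and mild acid hydrolysis of the resulting 3-methoxyallylic alcohol with loss of water give the transposed enone (Stork–Danheiser transposition), after which C5 is no longer α to a carbonyl.

Step 10
Reactants: 16 4β-hydroxy-1-en-3-one
Product: 17 1-en-3-one with C4–H (C4 epimers; 4-CH2CH2C(CH3)2OTES)
Conditions: SmI2, THF/MeOH, −78 °C
Reagents that add atoms: none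
Why: SmI2 reduction of the α-hydroxy ketone (ketyl formation, expulsion of the C4 hydroxyl, protonation of the samarium enolate) removes the ketol oxygen; the C4 configuration is immaterial because C4 is enolised next.

Step 11
Reactants: 17 1-en-3-one with C4–H
Product: 19 4α-methyl-1-en-3-one (C4: CH3 α; CH2CH2C(CH3)2OTES β), via lithium dienolate 18 (not isolated)
Conditions: LiN(i-Pr)2 (LDA), THF, −78 °C; then MeI, DMPU, −78 → −20 °C
Reagents that add atoms: iodomethane, CI
Why: Kinetic α′-deprotonation at C4 (the only enolisable position, C10 being quaternary) and C-alkylation of the cross-conjugated dienolate with MeI on the α face, the β face being screened by C6 and its hydrogens held over C4 by the cis fusion, should set C4 with methyl α and chain β.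

Step 12
Reactants: 19 4α-methyl-1-en-3-one
Product: 20 saturated C3 ketone (4α-CH3; 4β-chain)
Conditions: H2 (1 atm), Pd/C, EtOAc, rt
Reagents that add atoms: none
Why: Heterogeneous hydrogenation saturates the disubstituted C1=C2 bond, while the hindered trisubstituted TIPS enol ether and the silyl ethers are inert.

Step 13
Reactants: 20 saturated C3 ketone
Product: 21 3β-alcohol
Conditions: LiBH(s-Bu)3 (L-Selectride), THF, −78 → 0 °C
Reagents that add atoms: none
Why: The bulky hydride attacks the C3 ketone along the equatorial trajectory on the α face, the axial β trajectory being blocked by syn-axial C6, and so should set the 3β (axial) alcohol cis to the C4 chain (substrate-controlled ketone reduction).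

Step 14
Reactants: 21 3β-alcohol
Product: 22 3β-(4-methoxybenzyl) ether
Conditions: NaH, PMBBr, Bu4NI (cat.), THF/DMF, 0 °C → rt
Reagents that add atoms: 4-methoxybenzyl bromide, COc1ccc(CBr)cc1
Why: Williamson etherification of the sodium alkoxide with the reactive benzylic bromide protects C3–OH with a group orthogonal to the silyl groups and to the later formate.

Step 15
Reactants: 22 3β-(4-methoxybenzyl) ether
Product: 23 keto diol (C8 ketone; C11–OH; side-chain tertiary OH; 3β-OPMB)
Conditions: HF·pyridine, pyridine, THF, 0 °C → rt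
Reagents that add atoms: none
Why: Fluoride-mediated desilylation cleaves the TIPS enol ether (to the C8 ketone), the primary TBS ether and the tertiary TES ether in one operation, the buffered acidic medium avoiding enolate chemistry at C9 (epimerisation, retro-aldol or β-elimination).

Step 16
Reactants: 23 keto diol
Product: 24 C8 exocyclic methylene diol
Conditions: Zn, CH2Br2, TiCl4, THF, 0 °C; then 23, CH2Cl2, 0 °C → rt
Reagents that add atoms: dibromomethane, BrCBr
Why: Takai–Lombardo methylenation with the non-basic titanium–zinc methylene reagent converts the hindered, epimerisable C8 ketone into the exocyclic alkene without touching C9 and tolerates the free hydroxyls and the PMB ether.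

Step 17
Reactants: 24 C8 exocyclic methylene diol
Product: 25 C11 iodide (tertiary OH free)
Conditions: PPh3, I2, imidazole, CH2Cl2, 0 °C → rt
Reagents that add atoms: iodine, II
Why: Appel-type iodination (alkoxyphosphonium formation, SN2 displacement by iodide) is selective for the primary C11 alcohol, the tertiary alcohol being unreactive under these conditions.

Step 18
Reactants: 25 C11 iodide
Product: 26 C11 iodide with side-chain formate
Conditions: AcOCHO (acetic formic anhydride), pyridine, 4-(dimethylamino)pyridine (DMAP, cat.), CH2Cl2, 0 °C → rt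
Reagents that add atoms: acetic formic anhydride, CC(=O)OC=O
Why: DMAP-catalysed acylation by the mixed anhydride occurs at its more electrophilic formyl carbon and formylates the only free (tertiary) hydroxyl.

Step 19
Reactants: 27 dimethyl 3-oxopentanedioate
Product: 29 methyl 4-hydroxy-6-methyl-2-oxo-2H-pyran-5-carboxylate, via acetylated diester 28 (not isolated)
Conditions: MgCl2, pyridine, AcCl, CH2Cl2, 0 °C → rt; then conc. H2SO4, 0 °C → rt
Reagents that add atoms: acetyl chloride, CC(Cl)=O
Why: Magnesium-chelate-controlled C-acylation of the active methylene followed by acid-promoted enol lactonisation of the acetyl enol onto the distal ester gives the 4-hydroxy-2-pyranone (pyrone annulation).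

Step 20
Reactants: 29 methyl 4-hydroxy-6-methyl-2-oxo-2H-pyran-5-carboxylate
Product: 30 methyl 6-methoxy-2-methyl-4-oxo-4H-pyran-3-carboxylate
Conditions: MeOTf, CH2Cl2, rt
Reagents that add atoms: methyl trifluoromethanesulfonate, COS(=O)(=O)C(F)(F)F
Why: O-Methylation of the neutral hydroxypyranone by the hard triflate occurs at the lactone carbonyl oxygen (the 4-OH being hydrogen-bonded to the ester), and loss of a proton gives the 2-methoxy-4-pyranone.

Step 21
Reactants: 30 methyl 6-methoxy-2-methyl-4-oxo-4H-pyran-3-carboxylate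
Product: 31 methyl 5-bromo-6-methoxy-2-methyl-4-oxo-4H-pyran-3-carboxylate
Conditions: N-bromosuccinimide, MeCN, rt, dark
Reagents that add atoms: N-bromosuccinimide, O=C1CCC(=O)N1Br
Why: Electrophilic bromination at C5, the only free ring position and the β-carbon of the methoxy enol ether, gives the vinyl bromide.

Step 22
Reactants: 26 C11 iodide with side-chain formate; 31 methyl 5-bromo-6-methoxy-2-methyl-4-oxo-4H-pyran-3-carboxylate
Product: 33 3β-PMB ether of the target (C11 bonded to the former C–Br carbon of the pyranone; formate in place), via alkylzinc iodide 32 (not isolated)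
Conditions: Zn dust (activated), LiCl, THF, 40 °C; then 31, Pd(OAc)2 (cat.), 2-dicyclohexylphosphino-2′,6′-dimethoxybiphenyl (SPhos, cat.), THF, rt → 50 °C
Reagents that add atoms: none
Why: LiCl-promoted zinc insertion gives a primary alkylzinc iodide that tolerates the formate, and Negishi cross-coupling (oxidative addition to the C–Br bond, transmetalation, reductive elimination favoured by the bulky biarylphosphine) forms the C11–pyranone bond without base and without touching any stereocentre.

Step 23
Reactants: 33 3β-PMB ether of the target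
Product: 34 CNP0292250.1
Conditions: DDQ, CH2Cl2/pH 7 buffer, 0 °C → rt
Reagents that add atoms: none
Why: DDQ oxidation of the electron-rich benzyl ether (hydride abstraction, hydrolysis of the oxocarbenium ion) liberates C3–OH under neutral conditions that spare the formate, the exocyclic alkene and the pyranone.

Compound list
1 | 2-methyl-1,4-benzoquinone (toluquinone) | CC1=CC(=O)C=CC1=O | starting material
2 | 2-methoxy-5-methylbenzene-1,4-diol | COc1cc(O)c(C)cc1O | intermediate (not isolated)
3 | 2-methoxy-5-methyl-1,4-benzoquinone | COC1=CC(=O)C(C)=CC1=O | intermediate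
4 | 3-[(tert-butyldimethylsilyl)oxy]propan-1-ol | CC(C)(C)[Si](C)(C)OCCCO | starting material
5 | 3-[(tert-butyldimethylsilyl)oxy]propanal | CC(C)(C)[Si](C)(C)OCCC=O | intermediate
6 | vinylmagnesium bromide | C=C[Mg]Br | starting material
7 | racemic 5-[(tert-butyldimethylsilyl)oxy]pent-1-en-3-ol | C=CC(O)CCO[Si](C)(C)C(C)(C)C | intermediate
8 | 5-[(tert-butyldimethylsilyl)oxy]pent-1-en-3-one | C=CC(=O)CCO[Si](C)(C)C(C)(C)C | intermediate
9 | (3Z)-5-[(tert-butyldimethylsilyl)oxy]-3-[(triisopropylsilyl)oxy]penta-1,3-diene | C=C/C(O[Si](C(C)C)(C(C)C)C(C)C)=C/CO[Si](C)(C)C(C)(C)C | intermediate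
10 | cis-fused endo adduct: H-5α, 10α-CH3, 9β-CH2OTBS; ring A 3-methoxy-2-ene-1,4-dione; ring B 8-OTIPS-7-ene | CC(C)[Si](C(C)C)(C(C)C)OC1=CC[C@H]2C(=O)C(OC)=CC(=O)[C@@]2(C)[C@H]1CO[Si](C)(C)C(C)(C)C | intermediate
11 | 4-bromo-2-methylbutan-2-ol | CC(C)(O)CCBr | starting material
12 | [(4-bromo-2-methylbutan-2-yl)oxy]triethylsilane | CC[Si](CC)(CC)OC(C)(C)CCBr | intermediate
13 | [3-methyl-3-(triethylsilyloxy)butyl]magnesium bromide | CC[Si](CC)(CC)OC(C)(C)CC[Mg]Br | intermediate (not isolated)
14 | C4 carbinol: 4β-OH, 4α-CH2CH2C(CH3)2OTES; ring A 3-methoxy-2-en-1-one; rest as 10 | CC(C)[Si](C(C)C)(C(C)C)OC1=CC[C@H]2[C@@](CCC(C)(C)O[Si](CC)(CC)CC)(O)C(OC)=CC(=O)[C@@]2(C)[C@H]1CO[Si](C)(C)C(C)(C)C | intermediate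
15 | allylic alcohol: 14 with C1 carbonyl reduced to CH–OH (C1 configuration not defined) | CC(C)[Si](C(C)C)(C(C)C)OC1=CC[C@H]2[C@@](CCC(C)(C)O[Si](CC)(CC)CC)(O)C(OC)=CC(O)[C@@]2(C)[C@H]1CO[Si](C)(C)C(C)(C)C | intermediate (not isolated)
16 | 4β-hydroxy-1-en-3-one: ring A C1=C2–C3=O, C4 carbinol as in 14 | CC(C)[Si](C(C)C)(C(C)C)OC1=CC[C@H]2[C@@](CCC(C)(C)O[Si](CC)(CC)CC)(O)C(=O)C=C[C@@]2(C)[C@H]1CO[Si](C)(C)C(C)(C)C | intermediate
17 | 1-en-3-one with C4–H (C4 epimers), 4-CH2CH2C(CH3)2OTES | CC(C)[Si](C(C)C)(C(C)C)OC1=CC[C@H]2C(CCC(C)(C)O[Si](CC)(CC)CC)C(=O)C=C[C@@]2(C)[C@H]1CO[Si](C)(C)C(C)(C)C | intermediate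
18 | lithium dienolate of 17 (C3–OLi, C3=C4, C1=C2) | CC(C)[Si](C(C)C)(C(C)C)OC1=CC[C@H]2C(CCC(C)(C)O[Si](CC)(CC)CC)=C(O[Li])C=C[C@@]2(C)[C@H]1CO[Si](C)(C)C(C)(C)C | intermediate (not isolated)
19 | 4α-methyl-4β-[3-methyl-3-(triethylsilyloxy)butyl]-1-en-3-one | CC(C)[Si](C(C)C)(C(C)C)OC1=CC[C@H]2[C@@](C)(CCC(C)(C)O[Si](CC)(CC)CC)C(=O)C=C[C@@]2(C)[C@H]1CO[Si](C)(C)C(C)(C)C | intermediate
20 | saturated C3 ketone: 4α-CH3, 4β-chain | CC(C)[Si](C(C)C)(C(C)C)OC1=CC[C@H]2[C@@](C)(CCC(C)(C)O[Si](CC)(CC)CC)C(=O)CC[C@@]2(C)[C@H]1CO[Si](C)(C)C(C)(C)C | intermediate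
21 | 3β-alcohol | CC(C)[Si](C(C)C)(C(C)C)OC1=CC[C@H]2[C@@](C)(CCC(C)(C)O[Si](CC)(CC)CC)[C@@H](O)CC[C@@]2(C)[C@H]1CO[Si](C)(C)C(C)(C)C | intermediate
22 | 3β-(4-methoxybenzyl) ether | CC(C)[Si](C(C)C)(C(C)C)OC1=CC[C@H]2[C@@](C)(CCC(C)(C)O[Si](CC)(CC)CC)[C@@H](OCc3ccc(OC)cc3)CC[C@@]2(C)[C@H]1CO[Si](C)(C)C(C)(C)C | intermediate
23 | keto diol: C8 ketone, C11–OH, side-chain tertiary OH, 3β-OPMB | O=C1CC[C@H]2[C@@](C)(CCC(C)(C)O)[C@@H](OCc3ccc(OC)cc3)CC[C@@]2(C)[C@H]1CO | intermediate
24 | C8 exocyclic methylene diol | C=C1CC[C@H]2[C@@](C)(CCC(C)(C)O)[C@@H](OCc3ccc(OC)cc3)CC[C@@]2(C)[C@H]1CO | intermediate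
25 | C11 iodide, tertiary OH free | C=C1CC[C@H]2[C@@](C)(CCC(C)(C)O)[C@@H](OCc3ccc(OC)cc3)CC[C@@]2(C)[C@H]1CI | intermediate
26 | C11 iodide with side-chain formate | C=C1CC[C@H]2[C@@](C)(CCC(C)(C)OC=O)[C@@H](OCc3ccc(OC)cc3)CC[C@@]2(C)[C@H]1CI | intermediate
27 | dimethyl 3-oxopentanedioate | COC(=O)CC(=O)CC(=O)OC | starting material
28 | dimethyl 2-acetyl-3-oxopentanedioate | COC(=O)CC(=O)C(C(C)=O)C(=O)OC | intermediate (not isolated)
29 | methyl 4-hydroxy-6-methyl-2-oxo-2H-pyran-5-carboxylate | COC(=O)C1=C(C)OC(=O)C=C1O | intermediate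
30 | methyl 6-methoxy-2-methyl-4-oxo-4H-pyran-3-carboxylate | COC(=O)c1c(C)oc(OC)cc1=O | intermediate
31 | methyl 5-bromo-6-methoxy-2-methyl-4-oxo-4H-pyran-3-carboxylate | COC(=O)c1c(C)oc(OC)c(Br)c1=O | intermediate
32 | C11 alkylzinc iodide from 26 | C=C1CC[C@H]2[C@@](C)(CCC(C)(C)OC=O)[C@@H](OCc3ccc(OC)cc3)CC[C@@]2(C)[C@H]1C[Zn]I | intermediate (not isolated)
33 | 3β-PMB ether of the target | C=C1CC[C@H]2[C@@](C)(CCC(C)(C)OC=O)[C@@H](OCc3ccc(OC)cc3)CC[C@@]2(C)[C@H]1Cc1c(OC)oc(C)c(C(=O)OC)c1=O | intermediate
34 | CNP0292250.1: H-5α, 10α-CH3, 9β-CH2-pyranone, 8-methylene, 4α-CH3, 4β-CH2CH2C(CH3)2OCHO, 3β-OH | C=C1CC[C@H]2[C@@](C)(CCC(C)(C)OC=O)[C@@H](O)CC[C@@]2(C)[C@H]1Cc1c(OC)oc(C)c(C(=O)OC)c1=O | target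

Total step count: 23.
Longest linear sequence: 18 steps (steps 2–6, 8–18, 22, 23).

Steps most likely to fail

Step 6. The chiral titanium complex may discriminate the two faces of the chelated quinone poorly, or the Lewis acid may strip the silyl enol ether before cycloaddition. Fallback: setting out from 3 and 9, the cycloaddition would be run without chiral control (thermally in toluene, or with achiral SnCl4), which should give racemic 10 with the same regiochemistry and endo sense. The racemate would be carried through steps 8–16 to racemic 24. Acylation of its primary alcohol with (S)-2-methoxy-2-phenylacetic acid (N,N′-dicyclohexylcarbodiimide, DMAP) would give the (S)-O-methylmandelate of 24 F1 and the diastereomeric (S)-O-methylmandelate of ent-24 F2. These would be separated by chromatography, and methanolysis of F1 (K2CO3, MeOH) would return the route to 24.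

Step 11. The methyl group may be delivered to the wrong face of the dienolate (syn to C6 instead of syn to H-5), giving the C4 epimer. Fallback: the order in which the two C4 substituents arrive would be reversed, so that the same facial preference places the chain instead of the methyl group. Setting out from 10, MeMgBr/CeCl3 would give the C4-methyl carbinol F3. Reduction with i-Bu2AlH to the allylic alcohol F4 (not isolated) and oxalic acid work-up would give the 4-hydroxy-4-methyl enone F5. SmI2 would give the 4-methyl enone F6. The silyl ether iodide F7 would be made from 12 by Finkelstein exchange (NaI, acetone). The lithium dienolate F8 of F6 (LDA, THF, −78 °C) would be alkylated with F7 in THF/HMPA, which returns the route to 19.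

Step 22. Transmetalation and reductive elimination between the β-branched alkylzinc and the doubly flanked bromopyranone may be slow, so that protodezincation or β-hydride elimination takes over. Fallback: setting out from 24, TEMPO/PhI(OAc)2 oxidation of the primary alcohol would give the C11 aldehyde F9, used at once. Condensation with hydroxypyranone 29 (L-proline cat., diethyl 2,6-dimethyl-1,4-dihydropyridine-3,5-dicarboxylate as hydride donor, CH2Cl2, rt) would form the Knoevenagel alkylidene pyrandione F10 (not isolated), reduced in situ to the 3-alkylated 4-hydroxy-2-pyranone F11. MeOTf with 2,6-di-tert-butyl-4-methylpyridine would give the 2-methoxy-4-pyranone tertiary alcohol F12, and formylation as in step 18 would return the route to 33.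

Further compounds
F1 | step 6 | (S)-2-methoxy-2-phenylacetate ester at C11–O of 24 | C=C1CC[C@H]2[C@@](C)(CCC(C)(C)O)[C@@H](OCc3ccc(OC)cc3)CC[C@@]2(C)[C@H]1COC(=O)[C@@H](OC)c1ccccc1
F2 | step 6 | (S)-2-methoxy-2-phenylacetate ester at C11–O of ent-24 (separated and discarded) | C=C1CC[C@@H]2[C@](C)(CCC(C)(C)O)[C@H](OCc3ccc(OC)cc3)CC[C@]2(C)[C@@H]1COC(=O)[C@@H](OC)c1ccccc1
F3 | step 11 | C4-methyl carbinol from 10 (4α-CH3, 4β-OH; ring A 3-methoxy-2-en-1-one) | CC(C)[Si](C(C)C)(C(C)C)OC1=CC[C@H]2[C@@](C)(O)C(OC)=CC(=O)[C@@]2(C)[C@H]1CO[Si](C)(C)C(C)(C)C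
F4 | step 11 | allylic alcohol from F3 (C1 carbinol, configuration not defined; not isolated) | CC(C)[Si](C(C)C)(C(C)C)OC1=CC[C@H]2[C@@](C)(O)C(OC)=CC(O)[C@@]2(C)[C@H]1CO[Si](C)(C)C(C)(C)C
F5 | step 11 | 4β-hydroxy-4α-methyl-1-en-3-one | CC(C)[Si](C(C)C)(C(C)C)OC1=CC[C@H]2[C@@](C)(O)C(=O)C=C[C@@]2(C)[C@H]1CO[Si](C)(C)C(C)(C)C
F6 | step 11 | 4-methyl-1-en-3-one (C4 epimers) | CC(C)[Si](C(C)C)(C(C)C)OC1=CC[C@H]2C(C)C(=O)C=C[C@@]2(C)[C@H]1CO[Si](C)(C)C(C)(C)C
F7 | step 11 | triethyl[(4-iodo-2-methylbutan-2-yl)oxy]silane | CC[Si](CC)(CC)OC(C)(C)CCI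
F8 | step 11 | lithium dienolate of F6 (not isolated) | CC(C)[Si](C(C)C)(C(C)C)OC1=CC[C@H]2C(C)=C(O[Li])C=C[C@@]2(C)[C@H]1CO[Si](C)(C)C(C)(C)C
F9 | step 22 | C11 aldehyde from 24 | C=C1CC[C@H]2[C@@](C)(CCC(C)(C)O)[C@@H](OCc3ccc(OC)cc3)CC[C@@]2(C)[C@H]1C=O
F10 | step 22 | Knoevenagel alkylidene pyran-2,4-dione (alkene geometry not defined; not isolated) | C=C1CC[C@H]2[C@@](C)(CCC(C)(C)O)[C@@H](OCc3ccc(OC)cc3)CC[C@@]2(C)[C@H]1C=C1C(=O)OC(C)=C(C(=O)OC)C1=O
F11 | step 22 | 3-alkylated methyl 4-hydroxy-6-methyl-2-oxo-2H-pyran-5-carboxylate | C=C1CC[C@H]2[C@@](C)(CCC(C)(C)O)[C@@H](OCc3ccc(OC)cc3)CC[C@@]2(C)[C@H]1CC1=C(O)C(C(=O)OC)=C(C)OC1=O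
F12 | step 22 | 2-methoxy-4-pyranone with free tertiary alcohol (33 without the formyl group) | C=C1CC[C@H]2[C@@](C)(CCC(C)(C)O)[C@@H](OCc3ccc(OC)cc3)CC[C@@]2(C)[C@H]1Cc1c(OC)oc(C)c(C(=O)OC)c1=O
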